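Removing the ring oxygen O1 from the butenolide (O1, C2=O, C3, C4, C5) leaves a cyclobutenone. Its tetrasubstituted C3=C4 unit, carrying two benzyl groups, is the symmetrical alkyne 1,4-diphenylbut-2-yne, and its C2–C5 unit is benzylketene. A [2+2] cycloaddition of the keteniminium ion made from the 3-phenylpropanamide of twofold-symmetric trans-2,5-dimethylpyrrolidine with that alkyne forms C2–C3 and C4–C5, closes the four-membered carbocycle and sets the only stereocentre, C5, in one operation. Hydrolysis then gives the cyclobutenone, and a strain-driven Baeyer–Villiger oxidation reinserts O1 between C2 and C5 with retention, expanding the carbocycle to the lactone ring.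

Key step: step 3

Remark: atom labels O1 and C2 to C5 are those of the lactone ring of the target throughout. The descriptors are mutually consistent: the target is (5S), the cyclobutenone is (4S), and oxygen insertion with retention maps one onto the other because O1 takes the place and the CIP rank of the carbonyl carbon.

Amine 2 is defined as the enantiomer that gives the (4S)-ketone in step 3.

Step 1
Reactants: 1 3-phenylpropanoyl chloride; 2 trans-2,5-dimethylpyrrolidine (the enantiomer that gives the drawn configuration of 12)
Product: 3 1-(trans-2,5-dimethylpyrrolidin-1-yl)-3-phenylpropan-1-one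
Conditions: Et3N (1.5 equiv), DMAP (cat.), CH2Cl2, 0 °C → rt
Reagents that add atoms: none
Why: N-acylation of a secondary amine by an acid chloride under DMAP catalysis, which an unhindered acyl chloride should achieve even at the flanked nitrogen of 2 without touching either stereocentre of the amine.

Step 2
Reactants: 4 3-phenyl-1-propyne; 5 benzyl bromide
Product: 8 1,4-diphenylbut-2-yne, via (3-phenylprop-1-yn-1-yl)magnesium bromide 6 (not isolated), via (3-phenylprop-1-yn-1-yl)copper 7 (not isolated)
Conditions: EtMgBr, THF, 0 °C → rt; then CuBr·SMe2 (10 mol %), 5, THF, 50 °C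
Reagents that add atoms: none
Why: Copper-catalysed alkynylation of a benzylic halide: EtMgBr removes only the terminal C–H of 4 to give 6, transmetalation gives the alkynylcopper 7 (monovalent copper), SN2-type displacement of the bromide of 5 forms the sp–sp3 bond, and the absence of alkoxide or amine bases should keep the doubly activated CH2 groups from isomerising to allenes.

Step 3
Reactants: 3 1-(trans-2,5-dimethylpyrrolidin-1-yl)-3-phenylpropan-1-one; 8 1,4-diphenylbut-2-yne
Product: 12 (4S)-2,3,4-tribenzylcyclobut-2-en-1-one, via O-triflyliminium triflate 9 (not isolated), via keteniminium triflate 10 (not isolated), via cyclobuteniminium triflate 11 (not isolated)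
Conditions: Tf2O (1.1 equiv, slow addition), 2,4,6-collidine (1.2 equiv), 8 (2.5 equiv), CH2Cl2, −25 °C → 35 °C; then H2O, 0 °C → rt
Reagents that add atoms: water, O
Why: Proposed new method: Tf2O O-sulfonylates amide 3 to 9, collidine removes the α-proton and triflate departs to give keteniminium ion 10; the π bond of alkyne 8 attacks its sp carbon (future C2) in the plane of the CHBn terminus and anti to benzyl, the vinyl-cation-like carbon (C4) is captured by the enamine carbon (future C5), and water hydrolyses iminium salt 11 and supplies the ketone oxygen. The closest known reaction types are the non-asymmetric keteniminium–alkyne [2+2] cycloaddition to cyclobutenones and the auxiliary-controlled keteniminium–alkene [2+2] cycloaddition to cyclobutanones with twofold-symmetric pyrrolidine amides; their combination on an alkyne is the untested part. The single ring, the carbocycle C2–C3–C4–C5, is closed in an asynchronous polar [2+2]: intermolecular C2–C3 bond formation, then four-membered closure by cation–enamine collapse at C4–C5, driven by the high energy of the vinyl cation. The stereocentre C5 is controlled by the auxiliary: as the iminium becomes coplanar with the new ring, the methyl group on the pyrrolidine carbon syn to C5 shields one face, so the C5 benzyl group should turn to the opposite face (least allylic 1,3-strain), which for the appropriate amine enantiomer corresponds to the (4S)-ketone. The only selectivity needed is this facial selectivity at C5, because the symmetrical alkyne removes regiochemistry and the twofold symmetry of the amine makes both N–C rotamers of 10 identical; slow addition of Tf2O to a solution already holding excess 8 should suppress self-condensation of 10. Once formed, C5 should be configurationally secure under the cold, near-neutral hydrolysis, since deprotonation there would give an antiaromatic cyclobutadiene.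

Step 4
Reactants: 12 (4S)-2,3,4-tribenzylcyclobut-2-en-1-one
Product: 13 (S)-maculalactone A, (5S)-3,4,5-tribenzylfuran-2(5H)-one
Conditions: mCPBA (1.2 equiv), CH2Cl2, 0 °C; cold aq Na2S2O3/NaHCO3 quench
Reagents that add atoms: mCPBA, O=C(OO)c1cccc(Cl)c1
Why: Baeyer–Villiger oxidation: the peracid adds to the strained carbonyl and in the Criegee intermediate the secondary sp3 carbon (C5) should migrate in preference to the alkenyl carbon, with retention, so that O1 enters between C2 and C5, and strain release should make this fast at 0 °C, ahead of epoxidation of the electron-poor tetrasubstituted alkene.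

Compound list
1 | 3-phenylpropanoyl chloride | O=C(Cl)CCc1ccccc1 | starting material
2 | trans-2,5-dimethylpyrrolidine (one enantiomer; configuration of the amine not encoded in the SMILES of 2, 3 and 9–11) | N1C(C)CCC1C | starting material
3 | 1-(trans-2,5-dimethylpyrrolidin-1-yl)-3-phenylpropan-1-one | O=C(CCc1ccccc1)N1C(C)CCC1C | intermediate
4 | 3-phenyl-1-propyne | C#CCc1ccccc1 | starting material
5 | benzyl bromide | BrCc1ccccc1 | starting material
6 | (3-phenylprop-1-yn-1-yl)magnesium bromide | Br[Mg]C#CCc1ccccc1 | intermediate
7 | (3-phenylprop-1-yn-1-yl)copper | [Cu]C#CCc1ccccc1 | intermediate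
8 | 1,4-diphenylbut-2-yne | C(C#CCc1ccccc1)c1ccccc1 | intermediate
9 | trans-2,5-dimethyl-1-{3-phenyl-1-[(trifluoromethanesulfonyl)oxy]propylidene}pyrrolidin-1-ium trifluoromethanesulfonate | FC(F)(F)S(=O)(=O)OC(CCc1ccccc1)=[N+]1C(C)CCC1C.[O-]S(=O)(=O)C(F)(F)F | intermediate
10 | trans-2,5-dimethyl-1-(3-phenylprop-1-en-1-ylidene)pyrrolidin-1-ium trifluoromethanesulfonate | C(Cc1ccccc1)=C=[N+]1C(C)CCC1C.[O-]S(=O)(=O)C(F)(F)F | intermediate
11 | trans-2,5-dimethyl-1-[(4S)-2,3,4-tribenzylcyclobut-2-en-1-ylidene]pyrrolidin-1-ium trifluoromethanesulfonate | [N+]1(=C2[C@@H](Cc3ccccc3)C(Cc3ccccc3)=C2Cc2ccccc2)C(C)CCC1C.[O-]S(=O)(=O)C(F)(F)F | intermediate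
12 | (4S)-2,3,4-tribenzylcyclobut-2-en-1-one | O=C1[C@@H](Cc2ccccc2)C(Cc2ccccc2)=C1Cc1ccccc1 | intermediate
13 | (S)-maculalactone A, (5S)-3,4,5-tribenzylfuran-2(5H)-one | O=C1O[C@@H](Cc2ccccc2)C(Cc2ccccc2)=C1Cc1ccccc1 | target

Total step count: 4 (steps 1 and 2 run in parallel).
Longest linear sequence: 3 steps (step 1 or step 2, then steps 3 and 4).

Steps most likely to fail

Step 3 is the riskiest. Several things may go wrong:
- The facial selectivity of the ring closure at C5 may be poor.
- The unhindered keteniminium ion may self-condense or be captured by collidine.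
- The activated amide may attack its own phenyl ring in an intramolecular electrophilic substitution.
- Base may shift the ring double bond towards a benzylic position, which would open an epimerisation path.
- The cyclobutenone may undergo thermal 4π ring-opening to a vinylketene if warmed.

The fallback uses known chemistry and takes the stereocentre from the chiral pool instead of creating it. It sets out from 1 and returns at 13. Acid chloride 1 acylates commercial methyl (2S)-2-hydroxy-3-phenylpropanoate (pyridine, DMAP, CH2Cl2) to give methyl (2S)-3-phenyl-2-[(3-phenylpropanoyl)oxy]propanoate F1. Dieckmann condensation (LiHMDS, THF, −78 °C) should close this to (5S)-3,5-dibenzyl-4-hydroxyfuran-2(5H)-one F2, whose tetronate anion protects C5 from further deprotonation. O-Triflation (Tf2O, iPr2NEt, CH2Cl2, −78 °C) gives (5S)-3,5-dibenzyl-2-oxo-2,5-dihydrofuran-4-yl trifluoromethanesulfonate F3. Negishi coupling with benzylzinc bromide (Pd(PPh3)4, zerovalent palladium, THF, rt) then installs the C4 benzyl group under neutral conditions and delivers 13.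

Step 4 may fail in three ways: the alkenyl carbon may migrate instead of the sp3 carbon and give the enol lactone, the strained alkene may be epoxidised, or the product may racemise through its aromatic 2-hydroxyfuran tautomer on contact with base. The fallback carries the ring oxygen from the start as a carbinol, so no oxygen insertion is needed. It sets out from 4 and returns at 13. Lithiation of 4 (n-BuLi, THF, −78 °C) and acylation with N-methoxy-N-methyl-2-phenylacetamide give 1,5-diphenylpent-3-yn-2-one F4. Noyori asymmetric transfer hydrogenation (RuCl[(S,S)-TsDPEN](p-cymene), iPrOH, rt, base-free) should give (2S)-1,5-diphenylpent-3-yn-2-ol F5. Copper-catalysed anti-carbomagnesiation with BnMgCl (3 equiv, CuBr·SMe2 cat., THF/toluene, 0 → 60 °C), directed by the magnesium alkoxide, places benzyl on the alkyne carbon next to the carbinol and gives the chelate (5S)-3,4,5-tribenzyl-2,5-dihydro-1,2-oxamagnesole F6. CO2 turns the alkenyl–magnesium bond into the carboxylate of (2Z,4S)-2,3-dibenzyl-4-hydroxy-5-phenylpent-2-enoic acid F7, which should lactonise to 13 on acidic work-up.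

Step 2 may fail through prototropic isomerisation of the benzylic–propargylic CH2 groups to allenes and conjugated dienes under the basic organometallic conditions, or through Wurtz-type homocoupling of the benzyl halide. The fallback forms both sp–sp3 bonds by neutral palladium catalysis, with no acetylide anion present. It sets out from 5 and returns at 8. Twofold Stille coupling of 5 (2 equiv) with commercial bis(tributylstannyl)acetylene (Pd(PPh3)4, THF, 65 °C) runs through tributyl(3-phenylprop-1-yn-1-yl)stannane F8 to give 8.

Further compounds
F1 | step 3 | methyl (2S)-3-phenyl-2-[(3-phenylpropanoyl)oxy]propanoate | COC(=O)[C@H](Cc1ccccc1)OC(=O)CCc1ccccc1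
F2 | step 3 | (5S)-3,5-dibenzyl-4-hydroxyfuran-2(5H)-one | O=C1O[C@@H](Cc2ccccc2)C(O)=C1Cc1ccccc1
F3 | step 3 | (5S)-3,5-dibenzyl-2-oxo-2,5-dihydrofuran-4-yl trifluoromethanesulfonate | O=C1O[C@@H](Cc2ccccc2)C(OS(=O)(=O)C(F)(F)F)=C1Cc1ccccc1
F4 | step 4 | 1,5-diphenylpent-3-yn-2-one | O=C(Cc1ccccc1)C#CCc1ccccc1
F5 | step 4 | (2S)-1,5-diphenylpent-3-yn-2-ol | O[C@@H](Cc1ccccc1)C#CCc1ccccc1
F6 | step 4 | (5S)-3,4,5-tribenzyl-2,5-dihydro-1,2-oxamagnesole | [Mg]1O[C@@H](Cc2ccccc2)C(Cc2ccccc2)=C1Cc1ccccc1
F7 | step 4 | (2Z,4S)-2,3-dibenzyl-4-hydroxy-5-phenylpent-2-enoic acid | OC(=O)/C(Cc1ccccc1)=C(/Cc1ccccc1)[C@@H](O)Cc1ccccc1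
F8 | step 2 | tributyl(3-phenylprop-1-yn-1-yl)stannane | CCCC[Sn](CCCC)(CCCC)C#CCc1ccccc1
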